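**Retrosynthetic overview**
1. The target comes from its ring C aryl MOM ether by one mild acidolysis. Rings: A = benzo ring, B = dihydrofuran, C = 4-hydroxy-3,5-dimethoxyphenyl, D = 3,5-dihydroxyphenyl.
2. Feature: in ring D the oxygen-bearing carbons C3' and C5' alternate with CH carbons and C1' carries the styryl carbon, which is the pattern of a folded cinnamoyl–CO–CH2–CO–CH2–CO–CH3 chain. Both ring bonds at C1' are cut, C1'–C2' (Claisen acylation) and C1'–C6' (aldol), giving the N-methoxy-N-methyl cinnamamide of the A/B/C core and acetylacetone.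
3. The cinnamamide comes from Heck coupling of the 5-bromo A/B/C core with N-methoxy-N-methylacrylamide.
4. Ring B comes from enantioselective rhodium-carbene insertion of an aryl diazoacetate into the benzylic C–H of its ortho benzyl ether (C2–C3 bond), then C3 epimerisation to trans and ester reduction.
5. The diazo ester comes from 5-bromo-o-vanillin (one-carbon homologation to the arylacetate) and a MOM-protected syringyl alcohol. Ring order: B first, D last.

Key step: step 12

Assumption: dirhodium tetrakis[N-phthaloyl-(S)-tert-leucinate] is taken to give the 2R configuration at the insertion carbon, as with simpler 2-(benzyloxy)aryl diazoacetates; if the sense is opposite here, the (R)-tert-leucinate catalyst is used and nothing else changes.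
Remark on protecting groups: the C3 hydroxymethyl group is carried free through steps 11 and 12 (as its lithium alkoxide in step 12, at the cost of one extra equivalent of dianion), so that only the easily cleaved aryl MOM ether remains for the last step.

**Route**

Step 1
Reactants: 1 5-bromo-2-hydroxy-3-methoxybenzaldehyde
Product: 2 5-bromo-3-methoxy-2-(methoxymethoxy)benzaldehyde
Conditions: MOMCl, i-Pr2NEt, CH2Cl2, 0 °C → rt
Reagents that add atoms: chloromethyl methyl ether (MOMCl), COCCl
Why: O-alkylation of the phenoxide by the chloromethyl ether (MOM protection) masks the acidic phenol, which would otherwise consume the hydroxide catalyst and deactivate the aldehyde in step 2.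

Step 2
Reactants: 2 5-bromo-3-methoxy-2-(methoxymethoxy)benzaldehyde; 3 methyl (methylsulfinyl)methyl sulfide (FAMSO)
Product: 4 5-bromo-1-methoxy-2-(methoxymethoxy)-3-[2-(methylsulfanyl)-2-(methylsulfinyl)ethenyl]benzene
Conditions: benzyltrimethylammonium hydroxide (40% in MeOH, 0.3 equiv), THF, reflux
Reagents that add atoms: none
Why: Knoevenagel-type condensation of the methylene of 3, acidified by its two sulfur groups, with the non-enolisable aryl aldehyde gives the ketene dithioacetal S-oxide, which carries the new carbon at the carboxylic acid oxidation level.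

Step 3
Reactants: 4 5-bromo-1-methoxy-2-(methoxymethoxy)-3-[2-(methylsulfanyl)-2-(methylsulfinyl)ethenyl]benzene
Product: 5 methyl 2-(5-bromo-2-hydroxy-3-methoxyphenyl)acetate
Conditions: HCl (3 M in MeOH), 55 °C; then NaHCO3 before concentration
Reagents that add atoms: methanol, CO
Why: Acid-catalysed methanolysis of the ketene dithioacetal S-oxide (protonation at the benzylic carbon, addition of methanol, loss of both sulfur groups as the disulfide) completes the one-carbon homologation of the aldehyde to the arylacetate, and the same acid cleaves the aryl MOM acetal to free the phenol for step 6.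

Step 4
Reactants: 6 syringaldehyde (4-hydroxy-3,5-dimethoxybenzaldehyde)
Product: 7 3,5-dimethoxy-4-(methoxymethoxy)benzaldehyde
Conditions: MOMCl, i-Pr2NEt, CH2Cl2, 0 °C → rt
Reagents that add atoms: chloromethyl methyl ether (MOMCl), COCCl
Why: MOM protection by O-alkylation of the hindered but acidic phenol gives an acetal that should be inert to hydride, Mitsunobu, carbene, alkoxide, Heck and dianion conditions and is removable at the end with mild acid.

Step 5
Reactants: 7 3,5-dimethoxy-4-(methoxymethoxy)benzaldehyde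
Product: 8 [3,5-dimethoxy-4-(methoxymethoxy)phenyl]methanol
Conditions: NaBH4, MeOH, 0 °C
Reagents that add atoms: none
Why: Hydride reduction of the aryl aldehyde to the benzylic alcohol with NaBH4 leaves the acetal untouched.

Step 6
Reactants: 5 methyl 2-(5-bromo-2-hydroxy-3-methoxyphenyl)acetate; 8 [3,5-dimethoxy-4-(methoxymethoxy)phenyl]methanol
Product: 9 methyl 2-[5-bromo-2-{[3,5-dimethoxy-4-(methoxymethoxy)phenyl]methoxy}-3-methoxyphenyl]acetate
Conditions: PPh3, DIAD, THF, 0 °C → rt
Reagents that add atoms: none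
Why: Mitsunobu etherification, in which the phenoxide of 5 displaces the phosphonium-activated benzylic alcohol under neutral conditions that spare the methyl ester and the MOM acetal, avoids isolating a labile electron-rich benzylic halide.

Step 7
Reactants: 9 methyl 2-[5-bromo-2-{[3,5-dimethoxy-4-(methoxymethoxy)phenyl]methoxy}-3-methoxyphenyl]acetate
Product: 10 methyl 2-[5-bromo-2-{[3,5-dimethoxy-4-(methoxymethoxy)phenyl]methoxy}-3-methoxyphenyl]-2-diazoacetate
Conditions: 4-acetamidobenzenesulfonyl azide, DBU, MeCN, 0 °C → rt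
Reagents that add atoms: 4-acetamidobenzenesulfonyl azide, CC(=O)Nc1ccc(cc1)S(=O)(=O)N=[N+]=[N-]
Why: Regitz diazo transfer, in which the DBU-generated arylacetate enolate takes the diazo group from the sulfonyl azide, gives the donor/acceptor diazo ester.

Step 8
Reactants: 10 methyl 2-[5-bromo-2-{[3,5-dimethoxy-4-(methoxymethoxy)phenyl]methoxy}-3-methoxyphenyl]-2-diazoacetate
Product: 11 methyl (2R,3S)-5-bromo-2-[3,5-dimethoxy-4-(methoxymethoxy)phenyl]-7-methoxy-2,3-dihydro-1-benzofuran-3-carboxylate (cis)
Conditions: dirhodium tetrakis[N-phthaloyl-(S)-tert-leucinate] (1 mol %), toluene, −78 °C, slow addition of 10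
Reagents that add atoms: none
Why: Intramolecular 1,5 C–H insertion of the donor/acceptor rhodium carbene into the benzylic C–H bond next to the ether oxygen closes ring B by the C2–C3 bond; the chiral carboxylate ligands select one of the two enantiotopic benzylic hydrogens and so set C2 as R, and the concerted insertion at low temperature gives the kinetic cis ester (3S).

Step 9
Reactants: 11 methyl (2R,3S)-5-bromo-2-[3,5-dimethoxy-4-(methoxymethoxy)phenyl]-7-methoxy-2,3-dihydro-1-benzofuran-3-carboxylate (cis)
Product: 12 methyl (2R,3R)-5-bromo-2-[3,5-dimethoxy-4-(methoxymethoxy)phenyl]-7-methoxy-2,3-dihydro-1-benzofuran-3-carboxylate (trans)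
Conditions: NaOMe (0.5 equiv), MeOH–THF, rt
Reagents that add atoms: none
Why: Base-mediated epimerisation through the ester enolate should convert the cis ester into the thermodynamically favoured trans isomer (3R, aryl and ester on opposite faces), while C2 stays untouched because opening of ring B from the enolate would be the reverse of a disfavoured 5-endo-trig closure.

Step 10
Reactants: 12 methyl (2R,3R)-5-bromo-2-[3,5-dimethoxy-4-(methoxymethoxy)phenyl]-7-methoxy-2,3-dihydro-1-benzofuran-3-carboxylate (trans)
Product: 13 [(2R,3S)-5-bromo-2-[3,5-dimethoxy-4-(methoxymethoxy)phenyl]-7-methoxy-2,3-dihydro-1-benzofuran-3-yl]methanol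
Conditions: LiBH4, THF, 0 °C → rt
Reagents that add atoms: none
Why: Ester reduction with LiBH4 gives the primary alcohol without touching the aryl bromide or the MOM acetal; the change of the C3 descriptor from R to S reflects only the new substituent priority.

Step 11
Reactants: 13 [(2R,3S)-5-bromo-2-[3,5-dimethoxy-4-(methoxymethoxy)phenyl]-7-methoxy-2,3-dihydro-1-benzofuran-3-yl]methanol; 14 N-methoxy-N-methylprop-2-enamide
Product: 15 (2E)-3-[(2R,3S)-2-[3,5-dimethoxy-4-(methoxymethoxy)phenyl]-3-(hydroxymethyl)-7-methoxy-2,3-dihydro-1-benzofuran-5-yl]-N-methoxy-N-methylprop-2-enamide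
Conditions: Pd(OAc)2 (5 mol %), P(o-tol)3 (15 mol %), Et3N, DMF, 100 °C
Reagents that add atoms: none
Why: Mizoroki–Heck coupling (oxidative addition of the aryl bromide to zerovalent palladium, syn insertion of the acrylamide, syn β-hydride elimination) should give the E cinnamamide, with the free primary alcohol and both stereocentres inert.

Step 12
Reactants: 15 (2E)-3-[(2R,3S)-2-[3,5-dimethoxy-4-(methoxymethoxy)phenyl]-3-(hydroxymethyl)-7-methoxy-2,3-dihydro-1-benzofuran-5-yl]-N-methoxy-N-methylprop-2-enamide; 16 acetylacetone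
Product: 18 5-[(E)-2-[(2R,3S)-2-[3,5-dimethoxy-4-(methoxymethoxy)phenyl]-3-(hydroxymethyl)-7-methoxy-2,3-dihydro-1-benzofuran-5-yl]ethenyl]benzene-1,3-diol, via styryl triketone 17 (not isolated)
Conditions: 16 (2.3 equiv), LiN(i-Pr)2 (4.5 equiv), THF, 0 °C; add 15, −78 → 0 °C; then degassed 2 M aq KOH, MeOH, rt → 45 °C; NaH2PO4 to pH 6 at 0 °C
Reagents that add atoms: none
Why: The terminal carbanion of the dilithio dianion of 16 adds to the amide carbonyl of 15 (the hydroxymethyl group having taken up the first equivalent as its alkoxide), and the N,O-chelated lithium adduct holds until water arrives, so no second addition can occur; aqueous KOH then releases triketone 17, whose methyl terminus attacks the cinnamoyl carbonyl, and loss of water with enolisation of the two remaining ketones gives the resorcinol. The closest known reactions are the Claisen-type acylation of 1,3-diketone dianions by esters or N-methoxy-N-methyl amides and the base-mediated aldol aromatisation of 2,4,6-triketones to 5-substituted resorcinols, the laboratory counterpart of polyketide folding. Ring D closes in a 6-(enolendo)-exo-trig aldol, the only six-membered aldol open to 17 because its other terminus is a non-enolisable vinyl carbon. No stereocentre is formed: the E alkene lies outside the reacting array, C2 and C3 of ring B carry no acidic hydrogen, and the MOM group keeps the ring C phenol from opening ring B through a quinone methide in base. The step needs carbonyl attack over conjugate addition and C–C closure over O-closure; the hard dianion terminus and the chelating amide favour 1,2-acylation, and oxa-Michael closure to a dihydropyranone is reversible in base whereas aromatisation is not, so material should drain to 18 as long as the mixture stays basic until 17 is consumed (acid would dehydrate 17 to a 4-pyranone).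

Step 13
Reactants: 18 5-[(E)-2-[(2R,3S)-2-[3,5-dimethoxy-4-(methoxymethoxy)phenyl]-3-(hydroxymethyl)-7-methoxy-2,3-dihydro-1-benzofuran-5-yl]ethenyl]benzene-1,3-diol
Product: 19 gnetucleistol F
Conditions: HCl (1.25 M in MeOH), THF, 0 °C → rt
Reagents that add atoms: none
Why: Acid-catalysed transacetalisation of the aryl MOM ether to methanol frees the ring C phenol; since only this readily cleaved aryl acetal remains, the acid can be kept dilute and cold, which should protect the benzylic C2–O bond and the stilbene.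

**Compound list**
1 | 5-bromo-2-hydroxy-3-methoxybenzaldehyde | COc1cc(Br)cc(C=O)c1O | starting material
2 | 5-bromo-3-methoxy-2-(methoxymethoxy)benzaldehyde | COCOc1c(OC)cc(Br)cc1C=O | intermediate
3 | methyl (methylsulfinyl)methyl sulfide (FAMSO) | CSCS(C)=O | starting material
4 | 5-bromo-1-methoxy-2-(methoxymethoxy)-3-[2-(methylsulfanyl)-2-(methylsulfinyl)ethenyl]benzene (alkene geometry and sulfur configuration not controlled, both lost in step 3) | COCOc1c(OC)cc(Br)cc1C=C(SC)S(C)=O | intermediate
5 | methyl 2-(5-bromo-2-hydroxy-3-methoxyphenyl)acetate | COC(=O)Cc1cc(Br)cc(OC)c1O | intermediate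
6 | syringaldehyde (4-hydroxy-3,5-dimethoxybenzaldehyde) | COc1cc(C=O)cc(OC)c1O | starting material
7 | 3,5-dimethoxy-4-(methoxymethoxy)benzaldehyde | COCOc1c(OC)cc(C=O)cc1OC | intermediate
8 | [3,5-dimethoxy-4-(methoxymethoxy)phenyl]methanol | COCOc1c(OC)cc(CO)cc1OC | intermediate
9 | methyl 2-[5-bromo-2-{[3,5-dimethoxy-4-(methoxymethoxy)phenyl]methoxy}-3-methoxyphenyl]acetate | COC(=O)Cc1cc(Br)cc(OC)c1OCc1cc(OC)c(OCOC)c(OC)c1 | intermediate
10 | methyl 2-[5-bromo-2-{[3,5-dimethoxy-4-(methoxymethoxy)phenyl]methoxy}-3-methoxyphenyl]-2-diazoacetate | COC(=O)C(=[N+]=[N-])c1cc(Br)cc(OC)c1OCc1cc(OC)c(OCOC)c(OC)c1 | intermediate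
11 | methyl (2R,3S)-5-bromo-2-[3,5-dimethoxy-4-(methoxymethoxy)phenyl]-7-methoxy-2,3-dihydro-1-benzofuran-3-carboxylate (cis) | COCOc1c(OC)cc([C@@H]2Oc3c(OC)cc(Br)cc3[C@@H]2C(=O)OC)cc1OC | intermediate
12 | methyl (2R,3R)-5-bromo-2-[3,5-dimethoxy-4-(methoxymethoxy)phenyl]-7-methoxy-2,3-dihydro-1-benzofuran-3-carboxylate (trans) | COCOc1c(OC)cc([C@@H]2Oc3c(OC)cc(Br)cc3[C@H]2C(=O)OC)cc1OC | intermediate
13 | [(2R,3S)-5-bromo-2-[3,5-dimethoxy-4-(methoxymethoxy)phenyl]-7-methoxy-2,3-dihydro-1-benzofuran-3-yl]methanol | COCOc1c(OC)cc([C@@H]2Oc3c(OC)cc(Br)cc3[C@H]2CO)cc1OC | intermediate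
14 | N-methoxy-N-methylprop-2-enamide (N-methoxy-N-methylacrylamide) | C=CC(=O)N(C)OC | starting material
15 | (2E)-3-[(2R,3S)-2-[3,5-dimethoxy-4-(methoxymethoxy)phenyl]-3-(hydroxymethyl)-7-methoxy-2,3-dihydro-1-benzofuran-5-yl]-N-methoxy-N-methylprop-2-enamide | COCOc1c(OC)cc([C@@H]2Oc3c(OC)cc(/C=C/C(=O)N(C)OC)cc3[C@H]2CO)cc1OC | intermediate
16 | acetylacetone (pentane-2,4-dione) | CC(=O)CC(C)=O | starting material
17 | (7E)-8-[(2R,3S)-2-[3,5-dimethoxy-4-(methoxymethoxy)phenyl]-3-(hydroxymethyl)-7-methoxy-2,3-dihydro-1-benzofuran-5-yl]oct-7-ene-2,4,6-trione | COCOc1c(OC)cc([C@@H]2Oc3c(OC)cc(/C=C/C(=O)CC(=O)CC(C)=O)cc3[C@H]2CO)cc1OC | intermediate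
18 | 5-[(E)-2-[(2R,3S)-2-[3,5-dimethoxy-4-(methoxymethoxy)phenyl]-3-(hydroxymethyl)-7-methoxy-2,3-dihydro-1-benzofuran-5-yl]ethenyl]benzene-1,3-diol | COCOc1c(OC)cc([C@@H]2Oc3c(OC)cc(/C=C/c4cc(O)cc(O)c4)cc3[C@H]2CO)cc1OC | intermediate
19 | gnetucleistol F, 5-[(E)-2-[(2R,3S)-2-(4-hydroxy-3,5-dimethoxyphenyl)-3-(hydroxymethyl)-7-methoxy-2,3-dihydro-1-benzofuran-5-yl]ethenyl]benzene-1,3-diol | COc1cc([C@@H]2Oc3c(OC)cc(/C=C/c4cc(O)cc(O)c4)cc3[C@H]2CO)cc(OC)c1O | target

**Step count**
Total: 13 steps. Longest linear sequence: 11 steps (steps 1, 2, 3 and 6 to 13, from 1 to 19).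

**Steps most likely to fail**

Step 12. The aldol closure may stall because 17 rests in strong base as an unreactive dianion. Hydroxide could then cleave a diketone unit by retro-Claisen reaction, the central diketonate carbon could add to the styryl carbon in a 6-endo Michael closure to a cyclohexane-1,3-dione, or acid on work-up could dehydrate unreacted 17 to a 4-pyranone. Conjugate addition of the dianion to 15 is a further possible loss. The fallback sets out from 13 and comes back at 19, building the stilbene by a second Heck coupling instead of folding ring D. 3,5-Dihydroxybenzaldehyde would be protected (MOMCl, i-Pr2NEt) as 3,5-bis(methoxymethoxy)benzaldehyde F1 and methylenated by Wittig reaction (Ph3PCH3Br, KOt-Bu, THF) to 1-ethenyl-3,5-bis(methoxymethoxy)benzene F2. Heck coupling of 13 with F2 (Pd(OAc)2, P(o-tol)3, Et3N, DMF, 100 °C) should give [(2R,3S)-5-{(E)-2-[3,5-bis(methoxymethoxy)phenyl]ethenyl}-2-[3,5-dimethoxy-4-(methoxymethoxy)phenyl]-7-methoxy-2,3-dihydro-1-benzofuran-3-yl]methanol F3. Methanolic HCl as in step 13 would then remove all three MOM groups and give 19.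

Step 8. Discrimination between the two enantiotopic benzylic hydrogens may be poor, or the cis preference may be eroded, because the flanking 3-methoxy group and the 3,5-dimethoxy pattern of the benzyl ether change how the side chain sits in the catalyst pocket. The fallback sets out from 9 and comes back at 13, adding a chiral auxiliary that acts together with a prolinate catalyst and should give the trans ester directly. Ester 9 would be saponified (LiOH, THF–H2O) to 2-[5-bromo-2-{[3,5-dimethoxy-4-(methoxymethoxy)phenyl]methoxy}-3-methoxyphenyl]acetic acid F5. This would be esterified (EDC·HCl, DMAP, CH2Cl2) with (2R)-2-hydroxy-1-(pyrrolidin-1-yl)propan-1-one F4 (from methyl (R)-lactate and pyrrolidine) to give (2R)-1-oxo-1-(pyrrolidin-1-yl)propan-2-yl 2-[5-bromo-2-{[3,5-dimethoxy-4-(methoxymethoxy)phenyl]methoxy}-3-methoxyphenyl]acetate F6. Diazo transfer (4-acetamidobenzenesulfonyl azide, DBU) would give (2R)-1-oxo-1-(pyrrolidin-1-yl)propan-2-yl 2-[5-bromo-2-{[3,5-dimethoxy-4-(methoxymethoxy)phenyl]methoxy}-3-methoxyphenyl]-2-diazoacetate F7. Insertion with dirhodium tetrakis[N-(4-dodecylphenylsulfonyl)prolinate] in CH2Cl2 should give (2R)-1-oxo-1-(pyrrolidin-1-yl)propan-2-yl (2R,3R)-5-bromo-2-[3,5-dimethoxy-4-(methoxymethoxy)phenyl]-7-methoxy-2,3-dihydro-1-benzofuran-3-carboxylate F8. The auxiliary and catalyst are taken in the enantiomeric pairing expected to lead to the 2R series. LiBH4 would then release the auxiliary and give 13, so steps 8 to 10 are replaced.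

Step 9. Epimerisation may stop short of completion, or the ester enolate may expel the ring aryloxide, in which case re-closure would erode the configuration at C2. The fallback sets out from 11 and comes back at 13, moving the epimerisation to the aldehyde oxidation level, where a mild amine base suffices. Partial reduction of 11 (i-Bu2AlH, toluene, −78 °C) would give (2R,3S)-5-bromo-2-[3,5-dimethoxy-4-(methoxymethoxy)phenyl]-7-methoxy-2,3-dihydro-1-benzofuran-3-carbaldehyde F9. Catalytic DBU in CH2Cl2 should equilibrate it to the trans (2R,3R)-5-bromo-2-[3,5-dimethoxy-4-(methoxymethoxy)phenyl]-7-methoxy-2,3-dihydro-1-benzofuran-3-carbaldehyde F10. NaBH4 in MeOH would then give 13.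

**Further compounds**
F1 | step 12 | 3,5-bis(methoxymethoxy)benzaldehyde | COCOc1cc(C=O)cc(OCOC)c1
F2 | step 12 | 1-ethenyl-3,5-bis(methoxymethoxy)benzene | COCOc1cc(C=C)cc(OCOC)c1
F3 | step 12 | [(2R,3S)-5-{(E)-2-[3,5-bis(methoxymethoxy)phenyl]ethenyl}-2-[3,5-dimethoxy-4-(methoxymethoxy)phenyl]-7-methoxy-2,3-dihydro-1-benzofuran-3-yl]methanol | COCOc1c(OC)cc([C@@H]2Oc3c(OC)cc(/C=C/c4cc(OCOC)cc(OCOC)c4)cc3[C@H]2CO)cc1OC
F4 | step 8 | (2R)-2-hydroxy-1-(pyrrolidin-1-yl)propan-1-one | C[C@@H](O)C(=O)N1CCCC1
F5 | step 8 | 2-[5-bromo-2-{[3,5-dimethoxy-4-(methoxymethoxy)phenyl]methoxy}-3-methoxyphenyl]acetic acid | OC(=O)Cc1cc(Br)cc(OC)c1OCc1cc(OC)c(OCOC)c(OC)c1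
F6 | step 8 | (2R)-1-oxo-1-(pyrrolidin-1-yl)propan-2-yl 2-[5-bromo-2-{[3,5-dimethoxy-4-(methoxymethoxy)phenyl]methoxy}-3-methoxyphenyl]acetate | C[C@@H](OC(=O)Cc1cc(Br)cc(OC)c1OCc1cc(OC)c(OCOC)c(OC)c1)C(=O)N1CCCC1
F7 | step 8 | (2R)-1-oxo-1-(pyrrolidin-1-yl)propan-2-yl 2-[5-bromo-2-{[3,5-dimethoxy-4-(methoxymethoxy)phenyl]methoxy}-3-methoxyphenyl]-2-diazoacetate | C[C@@H](OC(=O)C(=[N+]=[N-])c1cc(Br)cc(OC)c1OCc1cc(OC)c(OCOC)c(OC)c1)C(=O)N1CCCC1
F8 | step 8 | (2R)-1-oxo-1-(pyrrolidin-1-yl)propan-2-yl (2R,3R)-5-bromo-2-[3,5-dimethoxy-4-(methoxymethoxy)phenyl]-7-methoxy-2,3-dihydro-1-benzofuran-3-carboxylate | COCOc1c(OC)cc([C@@H]2Oc3c(OC)cc(Br)cc3[C@H]2C(=O)O[C@H](C)C(=O)N4CCCC4)cc1OC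
F9 | step 9 | (2R,3S)-5-bromo-2-[3,5-dimethoxy-4-(methoxymethoxy)phenyl]-7-methoxy-2,3-dihydro-1-benzofuran-3-carbaldehyde (cis) | COCOc1c(OC)cc([C@@H]2Oc3c(OC)cc(Br)cc3[C@@H]2C=O)cc1OC
F10 | step 9 | (2R,3R)-5-bromo-2-[3,5-dimethoxy-4-(methoxymethoxy)phenyl]-7-methoxy-2,3-dihydro-1-benzofuran-3-carbaldehyde (trans) | COCOc1c(OC)cc([C@@H]2Oc3c(OC)cc(Br)cc3[C@H]2C=O)cc1OC
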